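**Retrosynthetic overview**

1. Ring numbering used below: C1 (sp2, carries the side chain), C2 (=CH), C3 (CHOH), C4 (=CH), C5 (C–OMe), C6 (CH–OAc). Enabling feature: C6 lies between C1 and the methoxy-substituted C5=C4 unit, so with C6 as a ketone the ring is a 4-oxy-6-methoxycyclohex-2-enone: C1 becomes an aldol donor, C4 a Michael acceptor terminus, and C2–C3 a glycolaldehyde unit.
2. Key disconnection: C3–C4 (Michael addition) and C1=C2 (aldol condensation) are made together in an amine-catalysed [4+2] annulation of an acyclic α-methoxy vinyl ketone with O-silyl glycolaldehyde. This closes the only ring, and the catalyst sets C3.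
3. Relay and unmasking: C3 directs C5 (PhSe enters anti to the silyl ether), C5 directs C6 (hydride anti to selenium, giving the trans-1,4 pattern). Selenoxide syn-elimination forms the C4=C5 enol ether only after C6 is sp3, so no cross-conjugated dienone (a phenol tautomer) is ever generated. The phenylselanyl group and the C6 ketone are the temporary activating group and oxidation level.
4. Acyclic part: the side-chain stereocentre is bought as (R)-epichlorohydrin and carried through an epoxide, an amide-enolate opening and a 1-methoxyvinyl ketone synthesis.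

Key step: step 5

Remark: the cyclohexenone from the key step is used as a mixture of epimers at its methoxy-bearing carbon, which is planarised in the next step; the descriptor of C3 changes from R to S in the final step only because CIP priorities change.

**Route**

Step 1
Reactants: 1 (R)-epichlorohydrin; 2 decylmagnesium bromide
Product: 4 (2R)-2-undecyloxirane, via chlorohydrin 3 (not isolated)
Conditions: 2 (1.2 equiv), CuI (5 mol %), THF, −40 → 0 °C; then 2 M aq NaOH, rt
Reagents that add atoms: none
Why: Copper-catalysed Grignard opening of the epoxide at its CH2 terminus followed by Williamson ring closure onto the CH2Cl carbon, so the bought stereocentre keeps its C–O bond throughout.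

Step 2
Reactants: 4 (2R)-2-undecyloxirane; 5 4-acetylmorpholine
Product: 6 (4R)-4-hydroxy-1-(morpholin-4-yl)pentadecan-1-one
Conditions: 5, LiN(iPr)2 (1.2 equiv), THF, −78 °C; then 4, −78 °C → rt; H2O
Reagents that add atoms: none
Why: Alkylation of an amide lithium enolate by SN2 opening of the terminal epoxide at CH2, which leaves the carbinol stereocentre untouched.

Step 3
Reactants: 6 (4R)-4-hydroxy-1-(morpholin-4-yl)pentadecan-1-one; 7 methyl vinyl ether
Product: 9 (6R)-6-hydroxy-2-methoxyheptadec-1-en-3-one, via 1-methoxyvinyllithium 8 (not isolated)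
Conditions: 7 (4 equiv), t-BuLi (3 equiv), THF, −78 → 0 °C; then 6, −78 → −20 °C; pH 7 buffer
Reagents that add atoms: none
Why: Weinreb-type ketone synthesis on a morpholine amide, in which one equivalent of 8 deprotonates the hydroxyl and a second adds only once because the tetrahedral lithium aminal survives until work-up.

Step 4
Reactants: 9 (6R)-6-hydroxy-2-methoxyheptadec-1-en-3-one
Product: 10 (6R)-2-methoxy-3-oxoheptadec-1-en-6-yl acetate
Conditions: Ac2O, pyridine, DMAP (cat.), CH2Cl2, 0 °C → rt
Reagents that add atoms: acetic anhydride CC(=O)OC(C)=O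
Why: DMAP-catalysed acetylation of the open-chain γ-hydroxy ketone under basic conditions that spare the acid-labile enol ether.

Step 5
Reactants: 10 (6R)-2-methoxy-3-oxoheptadec-1-en-6-yl acetate; 11 (tert-butyldimethylsilyloxy)acetaldehyde
Product: 14 (2R)-1-[(3R)-3-[(tert-butyldimethylsilyl)oxy]-5-methoxy-6-oxocyclohex-1-en-1-yl]tridecan-2-yl acetate (C5 epimers), via keto aldehyde 12 (not isolated), via aldol 13 (not isolated)
Conditions: 11 (1.5 equiv), (S)-2-[diphenyl(trimethylsilyloxy)methyl]pyrrolidine (10 mol %), 4-nitrophenol (20 mol %), toluene, 0 °C → rt; then p-TsOH·H2O (30 mol %), 40 °C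
Reagents that add atoms: none
Why: Proposed new method: aldehyde 11 condenses with the amine to an (E)-enamine that adds to the CH2 terminus of the α-methoxy vinyl ketone 10 (Michael addition, new C3–C4 bond), and after hydrolysis to 12 the acid promotes intramolecular aldol condensation of the ketone α'-CH2 (C1) onto the aldehyde (C2) with loss of water (new C1=C2 bond); the closest known reaction type is the diarylprolinol-ether-catalysed Michael addition of aldehydes to alkyl vinyl ketones with one-pot aldol condensation to 4-substituted cyclohex-2-enones, not yet shown for an α-alkoxy (captodative) vinyl ketone or an O-silyl glycolaldehyde donor. The single ring closes in the aldol step in a 6-(enolendo)-exo-trig mode, and dehydration leaves the alkene conjugated to the ketone. The retained new stereocentre C3 is set by the catalyst, whose diphenyl(silyloxy)methyl group shields one enamine face so that the enone should add to the other face and give the R aldehyde, as in known additions of aldehydes to nitroalkenes and vinyl ketones with the S catalyst; C5 forms unselectively and is erased later. The step needs Michael addition to outrun self-aldolisation of 11 and needs the donor-substituted acceptor to stay electrophilic: the catalyst has no acidic group to organise an aldol transition state, 4-nitrophenol activates the enone carbonyl by hydrogen bonding, and the conjugated ketone still polarises the terminal CH2. Ring-closure regiochemistry is unambiguous because only the α'-CH2 can reach the aldehyde through a six-membered ring, and the α-branched aldehyde 12 re-forms an enamine only slowly, which protects C3 from epimerisation.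

Step 6
Reactants: 14 (2R)-1-[(3R)-3-[(tert-butyldimethylsilyl)oxy]-5-methoxy-6-oxocyclohex-1-en-1-yl]tridecan-2-yl acetate
Product: 15 (2R)-1-[(3R,5R)-3-[(tert-butyldimethylsilyl)oxy]-5-methoxy-6-oxo-5-(phenylselanyl)cyclohex-1-en-1-yl]tridecan-2-yl acetate
Conditions: LiN(SiMe3)2 (1.1 equiv), THF, −78 °C; then PhSeCl (1.2 equiv), −78 °C
Reagents that add atoms: benzeneselenenyl chloride Cl[Se]c1ccccc1
Why: Kinetic deprotonation at the only α'-hydrogen gives the cross-conjugated lithium enolate, and electrophilic α-selenenylation should occur on the ring face anti to the silyloxy group two carbons away (1,3-induction as in α'-alkylations of 4-silyloxycyclohex-2-enones), setting the quaternary centre that relays to C6.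

Step 7
Reactants: 15 (2R)-1-[(3R,5R)-3-[(tert-butyldimethylsilyl)oxy]-5-methoxy-6-oxo-5-(phenylselanyl)cyclohex-1-en-1-yl]tridecan-2-yl acetate
Product: 16 (2R)-1-[(3R,5R,6S)-3-[(tert-butyldimethylsilyl)oxy]-6-hydroxy-5-methoxy-5-(phenylselanyl)cyclohex-1-en-1-yl]tridecan-2-yl acetate
Conditions: NaBH4, CeCl3·7H2O, MeOH, −78 → −40 °C
Reagents that add atoms: none
Why: Luche 1,2-reduction in which, with the large phenylselanyl group axial on the neighbouring quaternary carbon and the cerium-chelated methoxy group equatorial, hydride should add anti to selenium, so the new hydroxyl is cis to selenium and therefore trans to the ring silyl ether.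

Step 8
Reactants: 16 (2R)-1-[(3R,5R,6S)-3-[(tert-butyldimethylsilyl)oxy]-6-hydroxy-5-methoxy-5-(phenylselanyl)cyclohex-1-en-1-yl]tridecan-2-yl acetate
Product: 17 (2R)-1-[(3R,5R,6S)-6-acetoxy-3-[(tert-butyldimethylsilyl)oxy]-5-methoxy-5-(phenylselanyl)cyclohex-1-en-1-yl]tridecan-2-yl acetate
Conditions: Ac2O, DMAP, pyridine, CH2Cl2, rt
Reagents that add atoms: acetic anhydride CC(=O)OC(C)=O
Why: DMAP-catalysed acetylation of the hindered allylic alcohol, which touches no stereocentre and fixes the C6 acetate before any dienic system exists.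

Step 9
Reactants: 17 (2R)-1-[(3R,5R,6S)-6-acetoxy-3-[(tert-butyldimethylsilyl)oxy]-5-methoxy-5-(phenylselanyl)cyclohex-1-en-1-yl]tridecan-2-yl acetate
Product: 18 (2R)-1-[(3R,5R,6S)-6-acetoxy-3-hydroxy-5-methoxy-5-(phenylselanyl)cyclohex-1-en-1-yl]tridecan-2-yl acetate
Conditions: HF·pyridine, pyridine, THF, 0 °C → rt
Reagents that add atoms: none
Why: Fluoride-mediated cleavage of the secondary silyl ether on a robust substrate that has no enol ether yet, under buffered conditions that both acetates and the selenide tolerate.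

Step 10
Reactants: 18 (2R)-1-[(3R,5R,6S)-6-acetoxy-3-hydroxy-5-methoxy-5-(phenylselanyl)cyclohex-1-en-1-yl]tridecan-2-yl acetate
Product: 20 (2R)-1-[(3S,6S)-6-acetoxy-3-hydroxy-5-methoxycyclohexa-1,4-dien-1-yl]tridecan-2-yl acetate, via selenoxide 19 (not isolated)
Conditions: mCPBA (1.05 equiv), CH2Cl2, −78 °C; then i-Pr2NH (3 equiv), −78 → 20 °C
Reagents that add atoms: none
Why: Selenide oxidation and selenoxide syn-elimination (the β-hydroxy selenide route to allylic alcohols) should give the C4=C5 enol ether regioselectively, because the only syn β-hydrogen sits on the ring CH2 while the hydrogen on the acetoxy carbon is anti to selenium, and the amine-buffered, low-temperature conditions leave both carbinol centres untouched.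

**Compound list**

1 | (R)-epichlorohydrin | ClC[C@H]1CO1 | starting material
2 | decylmagnesium bromide | CCCCCCCCCC[Mg]Br | starting material
3 | (2R)-1-chlorotridecan-2-ol | ClC[C@H](O)CCCCCCCCCCC | intermediate
4 | (2R)-2-undecyloxirane | C1[C@H](O1)CCCCCCCCCCC | intermediate
5 | 4-acetylmorpholine | CC(=O)N1CCOCC1 | starting material
6 | (4R)-4-hydroxy-1-(morpholin-4-yl)pentadecan-1-one | O=C(N1CCOCC1)CC[C@H](O)CCCCCCCCCCC | intermediate
7 | methyl vinyl ether | COC=C | starting material
8 | 1-methoxyvinyllithium | [Li]C(=C)OC | intermediate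
9 | (6R)-6-hydroxy-2-methoxyheptadec-1-en-3-one | C=C(OC)C(=O)CC[C@H](O)CCCCCCCCCCC | intermediate
10 | (6R)-2-methoxy-3-oxoheptadec-1-en-6-yl acetate | C=C(OC)C(=O)CC[C@H](OC(C)=O)CCCCCCCCCCC | intermediate
11 | (tert-butyldimethylsilyloxy)acetaldehyde | O=CCO[Si](C)(C)C(C)(C)C | starting material
12 | (2R,8R)-2-[(tert-butyldimethylsilyl)oxy]-4-methoxy-1,5-dioxononadecan-8-yl acetate (C4 epimers) | O=C[C@H](O[Si](C)(C)C(C)(C)C)CC(OC)C(=O)CC[C@H](OC(C)=O)CCCCCCCCCCC | intermediate
13 | (2R)-1-[(3R)-3-[(tert-butyldimethylsilyl)oxy]-2-hydroxy-5-methoxy-6-oxocyclohexyl]tridecan-2-yl acetate (isomer mixture) | O=C1C(OC)C[C@@H](O[Si](C)(C)C(C)(C)C)C(O)C1C[C@H](OC(C)=O)CCCCCCCCCCC | intermediate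
14 | (2R)-1-[(3R)-3-[(tert-butyldimethylsilyl)oxy]-5-methoxy-6-oxocyclohex-1-en-1-yl]tridecan-2-yl acetate (C5 epimers) | O=C1C(OC)C[C@@H](O[Si](C)(C)C(C)(C)C)C=C1C[C@H](OC(C)=O)CCCCCCCCCCC | intermediate
15 | (2R)-1-[(3R,5R)-3-[(tert-butyldimethylsilyl)oxy]-5-methoxy-6-oxo-5-(phenylselanyl)cyclohex-1-en-1-yl]tridecan-2-yl acetate | O=C1[C@](OC)([Se]c2ccccc2)C[C@@H](O[Si](C)(C)C(C)(C)C)C=C1C[C@H](OC(C)=O)CCCCCCCCCCC | intermediate
16 | (2R)-1-[(3R,5R,6S)-3-[(tert-butyldimethylsilyl)oxy]-6-hydroxy-5-methoxy-5-(phenylselanyl)cyclohex-1-en-1-yl]tridecan-2-yl acetate | O[C@@H]1[C@](OC)([Se]c2ccccc2)C[C@@H](O[Si](C)(C)C(C)(C)C)C=C1C[C@H](OC(C)=O)CCCCCCCCCCC | intermediate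
17 | (2R)-1-[(3R,5R,6S)-6-acetoxy-3-[(tert-butyldimethylsilyl)oxy]-5-methoxy-5-(phenylselanyl)cyclohex-1-en-1-yl]tridecan-2-yl acetate | CC(=O)O[C@@H]1[C@](OC)([Se]c2ccccc2)C[C@@H](O[Si](C)(C)C(C)(C)C)C=C1C[C@H](OC(C)=O)CCCCCCCCCCC | intermediate
18 | (2R)-1-[(3R,5R,6S)-6-acetoxy-3-hydroxy-5-methoxy-5-(phenylselanyl)cyclohex-1-en-1-yl]tridecan-2-yl acetate | CC(=O)O[C@@H]1[C@](OC)([Se]c2ccccc2)C[C@@H](O)C=C1C[C@H](OC(C)=O)CCCCCCCCCCC | intermediate
19 | (2R)-1-[(3R,5R,6S)-6-acetoxy-3-hydroxy-5-methoxy-5-(phenylseleninyl)cyclohex-1-en-1-yl]tridecan-2-yl acetate | CC(=O)O[C@@H]1[C@](OC)([Se](=O)c2ccccc2)C[C@@H](O)C=C1C[C@H](OC(C)=O)CCCCCCCCCCC | intermediate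
20 | (2R)-1-[(3S,6S)-6-acetoxy-3-hydroxy-5-methoxycyclohexa-1,4-dien-1-yl]tridecan-2-yl acetate | CC(=O)O[C@@H]1C(OC)=C[C@@H](O)C=C1C[C@H](OC(C)=O)CCCCCCCCCCC | target

**Step count and risks**

Total steps: 10. Longest linear sequence: 10 steps (1 to 20).

Step 5 (Proposed new method). What may go wrong: conjugate addition to the donor-substituted enone may be slow, so that self-aldolisation of 11 and N-alkylation of the catalyst take over; the silyloxy carbon may also partly epimerise during the acid-promoted ring closure. Fallback with known chemistry, setting out from 6 and returning at 14, in which the methoxy group is brought in after the ring is made: CH2=CHMgBr converts 6 into (6R)-6-hydroxyheptadec-1-en-3-one F1 (inverse quench into cold dilute acid so that freed morpholine does not add to the enone), and acetylation gives (6R)-3-oxoheptadec-1-en-6-yl acetate F2. The established diarylprolinol-ether-catalysed Michael addition of 11 to this plain alkyl vinyl ketone gives (2R,8R)-2-[(tert-butyldimethylsilyl)oxy]-1,5-dioxononadecan-8-yl acetate F3. Under acid this closes through (2R)-1-[(3R)-3-[(tert-butyldimethylsilyl)oxy]-2-hydroxy-6-oxocyclohexyl]tridecan-2-yl acetate F4 to (2R)-1-[(3R)-3-[(tert-butyldimethylsilyl)oxy]-6-oxocyclohex-1-en-1-yl]tridecan-2-yl acetate F5. α'-Hydroxylation of the lithium enolate of F5 (LiN(SiMe3)2, then 2-(phenylsulfonyl)-3-phenyloxaziridine) gives (2R)-1-[(3R,5R)-3-[(tert-butyldimethylsilyl)oxy]-5-hydroxy-6-oxocyclohex-1-en-1-yl]tridecan-2-yl acetate F6, and O-methylation (MeI, Ag2O) returns to 14 as one C5 epimer.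

Step 7. What may go wrong: hydride may be delivered syn to selenium, or the relay may already be lost if selenium entered syn to the silyl ether in step 6; either would give the cis-1,4 pattern. Fallback, setting out from 15 and returning at 16: replace the substrate relay by catalyst control with a Corey–Bakshi–Shibata reduction (2-methyl-CBS-oxazaborolidine, catecholborane, toluene, −78 °C), choosing the catalyst enantiomer that delivers hydride to the required carbonyl face. This fallback forms no compound outside the list (F0).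

Step 10. What may go wrong: benzeneselenenic acid may re-add to the new enol ether, or a bis-allylic carbinol carbon may ionise and lose water or acetic acid (aromatisation), the free C3 hydroxyl making the product harder to keep neutral. Fallback, setting out from 17 and returning at 20, in which elimination precedes deprotection: mCPBA at −78 °C oxidises 17 to (2R)-1-[(3R,5R,6S)-6-acetoxy-3-[(tert-butyldimethylsilyl)oxy]-5-methoxy-5-(phenylseleninyl)cyclohex-1-en-1-yl]tridecan-2-yl acetate F7. Syn-elimination in the presence of i-Pr2NH gives the fully protected (2R)-1-[(3S,6S)-6-acetoxy-3-[(tert-butyldimethylsilyl)oxy]-5-methoxycyclohexa-1,4-dien-1-yl]tridecan-2-yl acetate F8, which can be purified on base-washed silica. AcOH-buffered Bu4NF in THF at 0 °C then removes the silyl ether to give 20.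

**Further compounds**

F1 | step 5 | (6R)-6-hydroxyheptadec-1-en-3-one | C=CC(=O)CC[C@H](O)CCCCCCCCCCC
F2 | step 5 | (6R)-3-oxoheptadec-1-en-6-yl acetate | C=CC(=O)CC[C@H](OC(C)=O)CCCCCCCCCCC
F3 | step 5 | (2R,8R)-2-[(tert-butyldimethylsilyl)oxy]-1,5-dioxononadecan-8-yl acetate | O=C[C@H](O[Si](C)(C)C(C)(C)C)CCC(=O)CC[C@H](OC(C)=O)CCCCCCCCCCC
F4 | step 5 | (2R)-1-[(3R)-3-[(tert-butyldimethylsilyl)oxy]-2-hydroxy-6-oxocyclohexyl]tridecan-2-yl acetate | O=C1CC[C@@H](O[Si](C)(C)C(C)(C)C)C(O)C1C[C@H](OC(C)=O)CCCCCCCCCCC
F5 | step 5 | (2R)-1-[(3R)-3-[(tert-butyldimethylsilyl)oxy]-6-oxocyclohex-1-en-1-yl]tridecan-2-yl acetate | O=C1CC[C@@H](O[Si](C)(C)C(C)(C)C)C=C1C[C@H](OC(C)=O)CCCCCCCCCCC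
F6 | step 5 | (2R)-1-[(3R,5R)-3-[(tert-butyldimethylsilyl)oxy]-5-hydroxy-6-oxocyclohex-1-en-1-yl]tridecan-2-yl acetate | O=C1[C@H](O)C[C@@H](O[Si](C)(C)C(C)(C)C)C=C1C[C@H](OC(C)=O)CCCCCCCCCCC
F0 | step 7 | none | none
F7 | step 10 | (2R)-1-[(3R,5R,6S)-6-acetoxy-3-[(tert-butyldimethylsilyl)oxy]-5-methoxy-5-(phenylseleninyl)cyclohex-1-en-1-yl]tridecan-2-yl acetate | CC(=O)O[C@@H]1[C@](OC)([Se](=O)c2ccccc2)C[C@@H](O[Si](C)(C)C(C)(C)C)C=C1C[C@H](OC(C)=O)CCCCCCCCCCC
F8 | step 10 | (2R)-1-[(3S,6S)-6-acetoxy-3-[(tert-butyldimethylsilyl)oxy]-5-methoxycyclohexa-1,4-dien-1-yl]tridecan-2-yl acetate | CC(=O)O[C@@H]1C(OC)=C[C@@H](O[Si](C)(C)C(C)(C)C)C=C1C[C@H](OC(C)=O)CCCCCCCCCCC
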